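**Retrosynthetic overview**
1. Last step: saponification and hydrolytic aromatization of a 4,4-dimethoxy-2-methylcyclohexenone adduct. The six-membered ring is bought as an arene, dearomatized to a quinone monoketal, carried through the coupling as a cyclohexenone ketal and re-aromatized only at the end; no other ring is formed.
2. Key disconnection: the bond between the aryl carbon that carries the side chain (aryl C1) and the vinyl CH. It is made in one flask from three components: an ethynyl carbinol, pinacolborane and the quinone monoketal (Zr-catalysed hydroboration, then Rh-catalysed 1,4-addition).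
3. Enabling feature: the para pair of ring oxygens on aryl C2 and C5. With C5 as ketone and C2 as dimethyl ketal, C1 is the β-carbon of the enone C5(=O)–C6=C1, while the C4 methyl sits α on the other enone arm and closes off the rival β-carbon C3. The (E)-CH=CH next to the tertiary carbinol is a syn-hydrometalated terminal alkyne.
4. Alkyne fragment: Wittig olefination (C2=C3 enoate) of an ynal with an α-homoprenyl stabilized ylide. The ynal comes from (2E,6E)-farnesol: terminal epoxide as masked aldehyde, Sharpless epoxidation for the carbinol centre, epoxy chloride to ethynyl carbinol.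

Key step: step 11

Remark: the terminal epoxide and the ring carbon created in the key step are carried as mixtures of epimers; both centres are destroyed later, so only the carbinol centre set by the Sharpless epoxidation matters. The four starting materials are taken as commercial.

**Route**

Step 1
Reactants: 1 (2E,6E)-farnesol
Product: 2 (2E,6E)-farnesyl acetate
Conditions: Ac2O, pyridine, DMAP (cat.), CH2Cl2, 0 °C to rt
Reagents that add atoms: acetic anhydride CC(=O)OC(C)=O
Why: Acylation of the primary allylic alcohol; the acetate deactivates the 2,3-alkene towards the electrophilic bromine of step 2.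

Step 2
Reactants: 2 (2E,6E)-farnesyl acetate
Product: 3 (2E,6E)-10-bromo-11-hydroxy-3,7,11-trimethyldodeca-2,6-dien-1-yl acetate (racemic at C10)
Conditions: NBS (1.1 equiv), THF/H2O, 0 °C
Reagents that add atoms: N-bromosuccinimide O=C1CCC(=O)N1Br; water O
Why: Bromohydrin formation in aqueous THF is expected to be selective for the terminal trisubstituted alkene (the 2,3-alkene is deactivated, the internal one is shielded in the coiled chain), with water opening the bromonium ion at the tertiary carbon; the new centre is racemic and is removed in step 7.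

Step 3
Reactants: 3 bromohydrin acetate
Product: 4 (2E,6E)-9-(3,3-dimethyloxiran-2-yl)-3,7-dimethylnona-2,6-dien-1-ol (racemic epoxide)
Conditions: K2CO3, MeOH, rt
Reagents that add atoms: none
Why: Carbonate in methanol closes the bromohydrin to the epoxide (intramolecular Williamson substitution) and removes the acetate by transesterification in the same operation.

Step 4
Reactants: 4 10,11-epoxyfarnesol
Product: 5 [(2S,3S)-3-[(3E)-6-(3,3-dimethyloxiran-2-yl)-4-methylhex-3-en-1-yl]-3-methyloxiran-2-yl]methanol (both epimers at the distal oxirane)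
Conditions: Ti(OiPr)4 (10 mol%), L-(+)-diethyl tartrate (12 mol%), t-BuOOH, 4 Å MS, CH2Cl2, −20 °C
Reagents that add atoms: tert-butyl hydroperoxide CC(C)(C)OO
Why: Sharpless asymmetric epoxidation touches only the allylic alcohol; with L-(+)-diethyl tartrate the (E)-allylic alcohol should give the (2S,3S)-epoxy alcohol, which fixes the configuration of the later C10 carbinol.

Step 5
Reactants: 5 bis-epoxy alcohol
Product: 6 (2R,3S)-2-(chloromethyl)-3-[(3E)-6-(3,3-dimethyloxiran-2-yl)-4-methylhex-3-en-1-yl]-3-methyloxirane
Conditions: PPh3, CCl4, NaHCO3, reflux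
Reagents that add atoms: tetrachloromethane ClC(Cl)(Cl)Cl
Why: Appel chlorination of the primary alcohol under bicarbonate-buffered conditions should leave both epoxides intact (the descriptor at C2 changes only because CH2Cl outranks the ring carbon).

Step 6
Reactants: 6 epoxy chloride
Product: 7 (3S,6E)-9-(3,3-dimethyloxiran-2-yl)-3,7-dimethylnon-6-en-1-yn-3-ol
Conditions: n-BuLi (3.3 equiv), THF, −40 °C; aq. NH4Cl
Reagents that add atoms: none
Why: Base-induced double elimination of a 2,3-epoxy chloride (lithiation next to chlorine opens the oxirane, a second equivalent eliminates LiCl to the alkyne, a third holds the acetylide); the C–O bond of the carbinol carbon is never broken, so the (S) configuration is kept, and the remote trisubstituted epoxide should not react at −40 °C.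

Step 7
Reactants: 7 epoxy alkynol
Product: 8 (4E,8S)-8-hydroxy-4,8-dimethyldec-4-en-9-ynal
Conditions: H5IO6 (1.2 equiv), THF/H2O, 0 °C
Reagents that add atoms: none
Why: Periodic acid hydrolyses the trisubstituted epoxide and cleaves the glycol (Malaprade-type cleavage) to the aldehyde and acetone, which releases the masked aldehyde without a protecting-group step.

Step 8
Reactants: 9 methyl (triphenyl-λ5-phosphanylidene)acetate; 10 5-bromo-2-methylpent-2-ene
Product: 11 methyl 6-methyl-2-(triphenyl-λ5-phosphanylidene)hept-5-enoate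
Conditions: 9 (2.0 equiv), NaI (10 mol%), MeCN, 80 °C; phosphonium salt removed by filtration from toluene
Reagents that add atoms: none
Why: C-Alkylation of the stabilized ylide by the primary halide (iodide-catalysed SN2) followed by transylidation with the second equivalent of 9 should give the α-substituted ylide.

Step 9
Reactants: 8 ynal; 11 α-homoprenyl ylide
Product: 12 methyl (2E,6E,10S)-10-hydroxy-6,10-dimethyl-2-(4-methylpent-3-en-1-yl)dodeca-2,6-dien-11-ynoate
Conditions: toluene, 60 °C
Reagents that add atoms: none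
Why: Wittig olefination with an α-branched stabilized ylide should place the ester trans to the new chain (2E), as is usual for stabilized ylides; the free tertiary alcohol and the alkyne do not interfere.

Step 10
Reactants: 13 4-methoxy-2-methylphenol
Product: 14 4,4-dimethoxy-2-methylcyclohexa-2,5-dien-1-one
Conditions: PhI(OAc)2, MeOH, 0 °C
Reagents that add atoms: methanol CO
Why: Oxidative dearomatization of a para-methoxyphenol with a hypervalent iodine reagent in methanol gives the quinone monoketal.

Step 11
Reactants: 12 alkyne ester; 14 quinone monoketal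
Product: 16 methyl (2E,6E,10S,11E)-12-(6,6-dimethoxy-4-methyl-3-oxocyclohex-4-en-1-yl)-10-hydroxy-6,10-dimethyl-2-(4-methylpent-3-en-1-yl)dodeca-2,6,11-trienoate (both epimers at the new ring carbon), via bis-borylated alkenylboronate 15 (not isolated)
Conditions: HBpin (2.3 equiv), Cp2Zr(H)Cl (10 mol%), Et3N (10 mol%), 50 °C; then 14 (1.5 equiv), [Rh(cod)OH]2 (3 mol%), K3PO4, dioxane/H2O, 40 °C
Reagents that add atoms: none
Why: Zirconium-hydride-catalysed syn-hydroboration of the terminal alkyne (the tertiary hydroxyl is borylated by a second equivalent of HBpin and freed again in the aqueous stage) gives the (E)-alkenylboronate 15, which transmetalates to the hydroxo-rhodium catalyst; the alkenyl–rhodium species inserts the unsubstituted C5=C6 bond of 14 and water protonates the rhodium enolate, which regenerates Rh–OH. The closest known reaction type is the Hayashi–Miyaura conjugate addition of alkenylboron reagents, made in the same flask by alkyne hydroboration, to cyclic enones, together with the rhodium-catalysed 1,4-addition of boron reagents to quinone monoketals. No ring is closed; the ring carbon that receives the side chain becomes a stereocentre without control, which is of no consequence because it turns into an sp2 carbon on aromatization in step 12. The E geometry follows from syn-addition of H–B with boron on the terminal carbon and should be kept through transmetalation and insertion, which go with retention. The step needs chemoselectivity for the alkyne over the two trisubstituted alkenes and the enoate, which the Zr–H catalyst should secure because it adds only to the terminal alkyne under these conditions. It also needs site-selectivity for C5 over C3 of the dienone and mono-addition, which the methyl group on C2 should secure, because α-substituted enones insert far more slowly, so both the second arm of 14 and the enone left in 16 stay untouched.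

Step 12
Reactants: 16 ketal adduct
Product: 19 (2E,6E,10S,11E)-12-(2,5-dihydroxy-4-methylphenyl)-10-hydroxy-6,10-dimethyl-2-(4-methylpent-3-en-1-yl)dodeca-2,6,11-trienoic acid (target), via lithium carboxylate 17 (not isolated), via enedione acid 18 (not isolated)
Conditions: LiOH·H2O, THF/MeOH/H2O, rt to 40 °C, Ar; then 0.5 M HCl to pH 3, 0 °C; then NaH2PO4/Na2HPO4 buffer, pH 7; extraction at pH 5
Reagents that add atoms: lithium hydroxide [Li+].[OH-]; water O
Why: Saponification is done on the still non-aromatic, air-stable ketone, then specific-acid hydrolysis of the dimethyl ketal gives the ene-1,4-dione, whose keto–enol tautomerization on neutralization gives the hydroquinone; the C10 carbinol should survive because at pH 3 the ring is still the electron-poor enedione and the alcohol is only an ordinary tertiary allylic alcohol.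

**Compound list**
1 | (2E,6E)-farnesol | CC(C)=CCC/C(C)=C/CC/C(C)=C/CO | starting material
2 | (2E,6E)-farnesyl acetate | CC(C)=CCC/C(C)=C/CC/C(C)=C/COC(C)=O | intermediate
3 | (2E,6E)-10-bromo-11-hydroxy-3,7,11-trimethyldodeca-2,6-dien-1-yl acetate (racemic at C10) | CC(C)(O)C(Br)CC/C(C)=C/CC/C(C)=C/COC(C)=O | intermediate
4 | (2E,6E)-9-(3,3-dimethyloxiran-2-yl)-3,7-dimethylnona-2,6-dien-1-ol (racemic epoxide) | CC1(C)OC1CC/C(C)=C/CC/C(C)=C/CO | intermediate
5 | [(2S,3S)-3-[(3E)-6-(3,3-dimethyloxiran-2-yl)-4-methylhex-3-en-1-yl]-3-methyloxiran-2-yl]methanol (epimers at the distal oxirane) | OC[C@@H]1O[C@@]1(C)CC/C=C(\C)CCC2OC2(C)C | intermediate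
6 | (2R,3S)-2-(chloromethyl)-3-[(3E)-6-(3,3-dimethyloxiran-2-yl)-4-methylhex-3-en-1-yl]-3-methyloxirane | ClC[C@@H]1O[C@@]1(C)CC/C=C(\C)CCC2OC2(C)C | intermediate
7 | (3S,6E)-9-(3,3-dimethyloxiran-2-yl)-3,7-dimethylnon-6-en-1-yn-3-ol | C#C[C@@](C)(O)CC/C=C(\C)CCC1OC1(C)C | intermediate
8 | (4E,8S)-8-hydroxy-4,8-dimethyldec-4-en-9-ynal | C#C[C@@](C)(O)CC/C=C(\C)CCC=O | intermediate
9 | methyl (triphenyl-λ5-phosphanylidene)acetate | COC(=O)C=P(c1ccccc1)(c1ccccc1)c1ccccc1 | starting material
10 | 5-bromo-2-methylpent-2-ene | CC(C)=CCCBr | starting material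
11 | methyl 6-methyl-2-(triphenyl-λ5-phosphanylidene)hept-5-enoate | COC(=O)C(CCC=C(C)C)=P(c1ccccc1)(c1ccccc1)c1ccccc1 | intermediate
12 | methyl (2E,6E,10S)-10-hydroxy-6,10-dimethyl-2-(4-methylpent-3-en-1-yl)dodeca-2,6-dien-11-ynoate | C#C[C@@](C)(O)CC/C=C(\C)CC/C=C(\CCC=C(C)C)C(=O)OC | intermediate
13 | 4-methoxy-2-methylphenol | COc1ccc(O)c(C)c1 | starting material
14 | 4,4-dimethoxy-2-methylcyclohexa-2,5-dien-1-one | COC1(OC)C=CC(=O)C(C)=C1 | intermediate
15 | methyl (2E,6E,10S,11E)-6,10-dimethyl-2-(4-methylpent-3-en-1-yl)-12-(4,4,5,5-tetramethyl-1,3,2-dioxaborolan-2-yl)-10-[(4,4,5,5-tetramethyl-1,3,2-dioxaborolan-2-yl)oxy]dodeca-2,6,11-trienoate | COC(=O)/C(CCC=C(C)C)=C/CC/C(C)=C/CC[C@](C)(OB1OC(C)(C)C(C)(C)O1)/C=C/B2OC(C)(C)C(C)(C)O2 | intermediate (not isolated)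
16 | methyl (2E,6E,10S,11E)-12-(6,6-dimethoxy-4-methyl-3-oxocyclohex-4-en-1-yl)-10-hydroxy-6,10-dimethyl-2-(4-methylpent-3-en-1-yl)dodeca-2,6,11-trienoate (epimers at the ring CH) | COC(=O)/C(CCC=C(C)C)=C/CC/C(C)=C/CC[C@](C)(O)/C=C/C1CC(=O)C(C)=CC1(OC)OC | intermediate
17 | lithium (2E,6E,10S,11E)-12-(6,6-dimethoxy-4-methyl-3-oxocyclohex-4-en-1-yl)-10-hydroxy-6,10-dimethyl-2-(4-methylpent-3-en-1-yl)dodeca-2,6,11-trienoate | [Li+].[O-]C(=O)/C(CCC=C(C)C)=C/CC/C(C)=C/CC[C@](C)(O)/C=C/C1CC(=O)C(C)=CC1(OC)OC | intermediate (not isolated)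
18 | (2E,6E,10S,11E)-10-hydroxy-6,10-dimethyl-12-(4-methyl-3,6-dioxocyclohex-4-en-1-yl)-2-(4-methylpent-3-en-1-yl)dodeca-2,6,11-trienoic acid | OC(=O)/C(CCC=C(C)C)=C/CC/C(C)=C/CC[C@](C)(O)/C=C/C1CC(=O)C(C)=CC1=O | intermediate (not isolated)
19 | (2E,6E,10S,11E)-12-(2,5-dihydroxy-4-methylphenyl)-10-hydroxy-6,10-dimethyl-2-(4-methylpent-3-en-1-yl)dodeca-2,6,11-trienoic acid | CC(C)=CCC/C(=C\CC/C(C)=C/CC[C@](C)(O)/C=C/c1cc(O)c(C)cc1O)C(=O)O | target

**Step count and risks**
Total steps: 12. Longest linear sequence: 10 (steps 1–7, 9, 11, 12).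

Steps most likely to fail:

1. Step 11. The hydroboration may be incomplete or may reduce the enoate, the alkenyl–rhodium species may be protonated before it inserts, or insertion may occur on the methyl-bearing arm of the dienone. The fallback sets out from 12 and returns at 19. Alkyne 12 is hydroborated as in step 11 but worked up with water, which should give methyl (2E,6E,10S,11E)-10-hydroxy-6,10-dimethyl-2-(4-methylpent-3-en-1-yl)-12-(4,4,5,5-tetramethyl-1,3,2-dioxaborolan-2-yl)dodeca-2,6,11-trienoate F1 as an isolable compound. Commercial 2-methylbenzene-1,4-diol is silylated (TBSCl, imidazole, DMF) to 1,4-bis[(tert-butyldimethylsilyl)oxy]-2-methylbenzene F2 and iodinated para to the methyl group (NIS, cat. TFA, MeCN, 0 °C) to 1,4-bis[(tert-butyldimethylsilyl)oxy]-2-iodo-5-methylbenzene F3. Suzuki–Miyaura coupling of F1 with F3 (Pd(dppf)Cl2, K3PO4, THF/H2O, 50 °C) forms the same aryl–vinyl bond with retention of the E geometry and should give methyl (2E,6E,10S,11E)-12-{2,5-bis[(tert-butyldimethylsilyl)oxy]-4-methylphenyl}-10-hydroxy-6,10-dimethyl-2-(4-methylpent-3-en-1-yl)dodeca-2,6,11-trienoate F4. LiOH·H2O in degassed THF/MeOH/H2O then removes both aryl silyl ethers and the methyl ester and gives 19 after acidification to pH 5.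

2. Step 12. Once the ring has aromatized, the tertiary allylic alcohol may ionize in the acidic stage (loss of configuration at C10, cyclization onto the ortho hydroxyl to a 2H-chromene), or methanol may be lost instead of the ketal being hydrolysed, so that one oxygen stays methylated. The fallback sets out from 16 and returns at 19; it accepts the loss of methanol on purpose and removes the methyl group oxidatively. TMSOTf and i-Pr2NEt in CH2Cl2 (−78 to 0 °C) silylate the tertiary alcohol, turn the ketal into the methyl enol ether and the ketone into its silyl enol ether, so that the ring aromatizes under amine-buffered conditions to methyl (2E,6E,10S,11E)-12-{2-methoxy-4-methyl-5-[(trimethylsilyl)oxy]phenyl}-6,10-dimethyl-2-(4-methylpent-3-en-1-yl)-10-[(trimethylsilyl)oxy]dodeca-2,6,11-trienoate F5, which is not isolated. K2CO3 in MeOH removes both trimethylsilyl groups and gives methyl (2E,6E,10S,11E)-10-hydroxy-12-(5-hydroxy-2-methoxy-4-methylphenyl)-6,10-dimethyl-2-(4-methylpent-3-en-1-yl)dodeca-2,6,11-trienoate F6. Saponification (LiOH·H2O, THF/MeOH/H2O) gives (2E,6E,10S,11E)-10-hydroxy-12-(5-hydroxy-2-methoxy-4-methylphenyl)-6,10-dimethyl-2-(4-methylpent-3-en-1-yl)dodeca-2,6,11-trienoic acid F7. Oxidative demethylation of the para-methoxyphenol with PhI(OAc)2 in MeCN/H2O at 0 °C gives (2E,6E,10S,11E)-10-hydroxy-6,10-dimethyl-12-(4-methyl-3,6-dioxocyclohexa-1,4-dien-1-yl)-2-(4-methylpent-3-en-1-yl)dodeca-2,6,11-trienoic acid F8, in which the allylic alcohol is flanked by an electron-poor ring. Na2S2O4 added to the same flask reduces F8 to 19 at neutral pH.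

3. Step 8. The SN2 alkylation of the weakly nucleophilic ylide by an unactivated homoallylic bromide may be slow and stop at partial conversion. The fallback sets out from 10 and returns at 12. Trimethyl phosphonoacetate is deprotonated (NaH, DMSO) and alkylated with 10 at 60 °C to give methyl 2-(dimethoxyphosphoryl)-6-methylhept-5-enoate F9. Horner–Wadsworth–Emmons reaction of F9 with aldehyde 8 under Masamune–Roush conditions (LiCl, DBU, MeCN) should give 12; any (2Z) isomer would have to be removed by chromatography.

**Further compounds**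
F1 | step 11 | methyl (2E,6E,10S,11E)-10-hydroxy-6,10-dimethyl-2-(4-methylpent-3-en-1-yl)-12-(4,4,5,5-tetramethyl-1,3,2-dioxaborolan-2-yl)dodeca-2,6,11-trienoate | COC(=O)/C(CCC=C(C)C)=C/CC/C(C)=C/CC[C@](C)(O)/C=C/B1OC(C)(C)C(C)(C)O1
F2 | step 11 | 1,4-bis[(tert-butyldimethylsilyl)oxy]-2-methylbenzene | Cc1cc(O[Si](C)(C)C(C)(C)C)ccc1O[Si](C)(C)C(C)(C)C
F3 | step 11 | 1,4-bis[(tert-butyldimethylsilyl)oxy]-2-iodo-5-methylbenzene | Cc1cc(O[Si](C)(C)C(C)(C)C)c(I)cc1O[Si](C)(C)C(C)(C)C
F4 | step 11 | methyl (2E,6E,10S,11E)-12-{2,5-bis[(tert-butyldimethylsilyl)oxy]-4-methylphenyl}-10-hydroxy-6,10-dimethyl-2-(4-methylpent-3-en-1-yl)dodeca-2,6,11-trienoate | COC(=O)/C(CCC=C(C)C)=C/CC/C(C)=C/CC[C@](C)(O)/C=C/c1cc(O[Si](C)(C)C(C)(C)C)c(C)cc1O[Si](C)(C)C(C)(C)C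
F5 | step 12 | methyl (2E,6E,10S,11E)-12-{2-methoxy-4-methyl-5-[(trimethylsilyl)oxy]phenyl}-6,10-dimethyl-2-(4-methylpent-3-en-1-yl)-10-[(trimethylsilyl)oxy]dodeca-2,6,11-trienoate | COC(=O)/C(CCC=C(C)C)=C/CC/C(C)=C/CC[C@](C)(O[Si](C)(C)C)/C=C/c1cc(O[Si](C)(C)C)c(C)cc1OC
F6 | step 12 | methyl (2E,6E,10S,11E)-10-hydroxy-12-(5-hydroxy-2-methoxy-4-methylphenyl)-6,10-dimethyl-2-(4-methylpent-3-en-1-yl)dodeca-2,6,11-trienoate | COC(=O)/C(CCC=C(C)C)=C/CC/C(C)=C/CC[C@](C)(O)/C=C/c1cc(O)c(C)cc1OC
F7 | step 12 | (2E,6E,10S,11E)-10-hydroxy-12-(5-hydroxy-2-methoxy-4-methylphenyl)-6,10-dimethyl-2-(4-methylpent-3-en-1-yl)dodeca-2,6,11-trienoic acid | OC(=O)/C(CCC=C(C)C)=C/CC/C(C)=C/CC[C@](C)(O)/C=C/c1cc(O)c(C)cc1OC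
F8 | step 12 | (2E,6E,10S,11E)-10-hydroxy-6,10-dimethyl-12-(4-methyl-3,6-dioxocyclohexa-1,4-dien-1-yl)-2-(4-methylpent-3-en-1-yl)dodeca-2,6,11-trienoic acid | OC(=O)/C(CCC=C(C)C)=C/CC/C(C)=C/CC[C@](C)(O)/C=C/C1=CC(=O)C(C)=CC1=O
F9 | step 8 | methyl 2-(dimethoxyphosphoryl)-6-methylhept-5-enoate | COC(=O)C(CCC=C(C)C)P(=O)(OC)OC
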